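The decalin (naphthalene numbering, aryloxy carbon = C2) is cut at its ring-fusion bond C4a–C8a. The key step exploits that C8a of rings A and B lies β to the oxygen-bearing C2, while the methyl-bearing quaternary C4a lies α to C4. An acyclic formyl enone, made in three steps from (R)-limonene oxide, therefore folds in one operation. Enamine Michael addition forms C4a–C8a (ring B), aldol condensation forms C3–C4 (ring A), and the C7 stereocentre sets C4a and C8a of the trans-fused enone. Enone reduction, equatorial methyl addition, O-arylation of the tertiary alcohol with a diaryliodonium salt, alkene hydration and two cross-couplings finish the target.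

Key step: step 4

Remark: ring A = C1–C4, C4a, C8a and ring B = C4a, C5–C8, C8a; compounds 1, 13, 14 and 20 are taken as catalogue compounds, and the cis/trans epoxide mixture of 1 is acceptable because both epoxide carbons become carbonyl carbons in step 1.

Step 1
Reactants: 1 (+)-limonene oxide, (4R)-1-methyl-4-(prop-1-en-2-yl)-7-oxabicyclo[4.1.0]heptane (cis/trans mixture)
Product: 3 (3R)-6-oxo-3-(prop-1-en-2-yl)heptanal, via limonene-1,2-diol 2 (not isolated)
Conditions: H5IO6, THF/H2O, 0 °C to rt
Reagents that add atoms: water, O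
Why: Acid-promoted hydrolysis of either epoxide diastereomer gives the 1,2-diol, which periodate cleaves (Malaprade glycol cleavage) without touching the 1,1-disubstituted alkene or the stereocentre that becomes C7 of the target.

Step 2
Reactants: 3 (3R)-6-oxo-3-(prop-1-en-2-yl)heptanal
Product: 4 (3E,6R)-6-(prop-1-en-2-yl)dec-3-ene-2,9-dione
Conditions: Ph3P=CHC(O)CH3, CH2Cl2, rt
Reagents that add atoms: 1-(triphenyl-λ5-phosphanylidene)propan-2-one, CC(=O)C=P(c1ccccc1)(c1ccccc1)c1ccccc1
Why: Wittig olefination with a stabilised ylide reacts with the aldehyde and not with the methyl ketone, and should give the (E)-enone.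

Step 3
Reactants: 4 (3E,6R)-6-(prop-1-en-2-yl)dec-3-ene-2,9-dione
Product: 6 (5R,7E)-2-methyl-9-oxo-5-(prop-1-en-2-yl)dec-7-enal (C2 epimers), via methyl enol ether 5 (not isolated)
Conditions: MeOCH2PPh3Cl, KN(SiMe3)2 (1.05 equiv of ylide), THF, −78 to 0 °C; then 2 M aq HCl, THF, rt
Reagents that add atoms: (methoxymethyl)triphenylphosphonium chloride, COC[P+](c1ccccc1)(c1ccccc1)c1ccccc1.[Cl-]; water, O
Why: Wittig methoxymethylenation with one equivalent of the non-stabilised ylide should prefer the more electrophilic saturated methyl ketone over the conjugated one, and mild acid hydrolysis of the enol ether gives the homologated aldehyde, whose new α-stereocentre does not matter because step 4 erases it.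

Step 4
Reactants: 6 (5R,7E)-2-methyl-9-oxo-5-(prop-1-en-2-yl)dec-7-enal
Product: 9 (4aR,7R,8aS)-4a-methyl-7-(prop-1-en-2-yl)-4a,5,6,7,8,8a-hexahydronaphthalen-2(1H)-one (trans-fused), via pyrrolidine enamine 7 (not isolated), via Michael adduct 8 (not isolated)
Conditions: pyrrolidine (30 mol %), AcOH (30 mol %), toluene (0.02 M), rt, then 60 °C
Reagents that add atoms: none
Why: Pyrrolidine condenses with the α-branched aldehyde of 6 to enamine 7 (which erases the C2 epimers), its β-carbon adds to the β-carbon of the tethered (E)-enone to form C4a–C8a, and in keto aldehyde 8 the methyl-ketone enamine attacks the non-enolisable formyl (iminium) carbon and loses water to give 9. The closest known reaction type is the Stork enamine version of the Robinson annulation of α,α-disubstituted aldehydes with methyl vinyl ketone, run here as an internal Michael–aldol sequence of a formyl enone because the vinyl ketone terminus is tied to the aldehyde chain. Ring B closes 6-(enolexo)-exo-trig and ring A closes 6-(enolendo)-exo-trig, and the only alternative aldol (through C1) would give a four-membered ring. C8a is set by a chair-like transition state with the C7 isopropenyl group and the enone arm both equatorial, and C4a is set in the same transition state because the bulky aminovinyl terminus should take the equatorial site (avoiding the axial hydrogens at C6 and C8), leaving the small methyl group axial and anti to H-8a, which is the trans ring fusion. The step needs trans over cis ring fusion, enamine formation at the aldehyde rather than the ketone, and intra- over intermolecular reaction; these rest on the size difference of the two groups at C4a, on the higher reactivity of the aldehyde towards the secondary amine, and on high dilution combined with six-membered closures.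

Step 5
Reactants: 9 (4aR,7R,8aS)-4a-methyl-7-(prop-1-en-2-yl)-4a,5,6,7,8,8a-hexahydronaphthalen-2(1H)-one
Product: 11 (4aS,7R,8aS)-4a-methyl-7-(prop-1-en-2-yl)octahydronaphthalen-2(1H)-one, via lithium enolate 10 (not isolated)
Conditions: Li, NH3(l), THF, t-BuOH (1 equiv), −78 °C; then NH4Cl
Reagents that add atoms: none
Why: Dissolving-metal (Birch-type) conjugate reduction of the enone stops at the enolate and leaves the isolated isopropenyl group and all three stereocentres untouched.

Step 6
Reactants: 11 (4aS,7R,8aS)-4a-methyl-7-(prop-1-en-2-yl)octahydronaphthalen-2(1H)-one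
Product: 12 (2R,4aS,7R,8aS)-2,4a-dimethyl-7-(prop-1-en-2-yl)decahydronaphthalen-2-ol (axial OH, equatorial 2-methyl)
Conditions: MeTi(OiPr)3 (2 equiv), hexane/CH2Cl2, −20 °C to rt; aq NH4F work-up
Reagents that add atoms: methyltitanium triisopropoxide, C[Ti](OC(C)C)(OC(C)C)OC(C)C
Why: 1,2-Addition of a bulky, weakly basic methyltitanium reagent to the conformationally locked trans-decalone should follow the equatorial trajectory (away from the axial hydrogens at C4 and C8a), which places the methyl group equatorial and the hydroxyl group axial, that is 2R.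

Step 7
Reactants: 13 4-bromo-2-chloro-1-iodobenzene; 14 1,3,5-trimethoxybenzene
Product: 16 (4-bromo-2-chlorophenyl)(2,4,6-trimethoxyphenyl)iodonium tosylate, via [hydroxy(tosyloxy)iodo]arene 15 (not isolated)
Conditions: mCPBA, TsOH·H2O, MeCN, 75 °C; then 14, 75 °C
Reagents that add atoms: p-toluenesulfonic acid, Cc1ccc(cc1)S(O)(=O)=O
Why: One-pot oxidation of the aryl iodide to the hypervalent iodine tosylate, followed by electrophilic aromatic substitution on the electron-rich arene, is a standard synthesis of unsymmetrical diaryliodonium salts.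

Step 8
Reactants: 12 (2R,4aS,7R,8aS)-2,4a-dimethyl-7-(prop-1-en-2-yl)decahydronaphthalen-2-ol; 16 (4-bromo-2-chlorophenyl)(2,4,6-trimethoxyphenyl)iodonium tosylate
Product: 17 4-bromo-2-chloro-1-{[(2R,4aS,7R,8aS)-2,4a-dimethyl-7-(prop-1-en-2-yl)decahydronaphthalen-2-yl]oxy}benzene
Conditions: NaN(SiMe3)2 (1.1 equiv), toluene, rt; then 16 (1.3 equiv), rt to 40 °C
Reagents that add atoms: none
Why: Metal-free O-arylation of a tertiary alkoxide with a diaryliodonium salt (ligand exchange at iodine, then ligand coupling) should transfer the electron-poorer, ortho-chloro-substituted aryl group and keep the trimethoxyphenyl group on iodine, and the C2 configuration is retained because only the O–H bond reacts.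

Step 9
Reactants: 17 4-bromo-2-chloro-1-{[(2R,4aS,7R,8aS)-2,4a-dimethyl-7-(prop-1-en-2-yl)decahydronaphthalen-2-yl]oxy}benzene
Product: 18 2-[(2R,4aS,7R,8aS)-7-(4-bromo-2-chlorophenoxy)-4a,7-dimethyldecahydronaphthalen-2-yl]propan-2-ol
Conditions: Mn(dpm)3 (10 mol %), PhSiH3, O2 (1 atm), i-PrOH, 0 °C to rt
Reagents that add atoms: dioxygen, O=O
Why: Mukaiyama hydration (metal-hydride hydrogen atom transfer, capture of the tertiary radical by O2, reduction) adds water in the Markovnikov sense to the only alkene present, so it is placed before the allyl groups are introduced.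

Step 10
Reactants: 18 2-[(2R,4aS,7R,8aS)-7-(4-bromo-2-chlorophenoxy)-4a,7-dimethyldecahydronaphthalen-2-yl]propan-2-ol
Product: 19 2-[(2R,4aS,7R,8aS)-7-(4-allyl-2-chlorophenoxy)-4a,7-dimethyldecahydronaphthalen-2-yl]propan-2-ol
Conditions: allylSnBu3, Pd(PPh3)4 (5 mol %), toluene, 100 °C
Reagents that add atoms: allyltributylstannane, C=CC[Sn](CCCC)(CCCC)CCCC
Why: In this Stille coupling zerovalent palladium inserts into the unhindered C–Br bond far faster than into the hindered C–Cl bond, so only the position para to oxygen is allylated.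

Step 11
Reactants: 20 2-allyl-4-bromophenol
Product: 21 2-allyl-4-(4,4,5,5-tetramethyl-1,3,2-dioxaborolan-2-yl)phenol
Conditions: B2pin2, Pd(dppf)Cl2 (3 mol %), KOAc, 1,4-dioxane, 85 °C
Reagents that add atoms: bis(pinacolato)diboron, CC1(C)OB(OC1(C)C)B1OC(C)(C)C(C)(C)O1
Why: Miyaura borylation of the aryl bromide with the weak base KOAc tolerates the free phenol and the allyl group.

Step 12
Reactants: 19 2-[(2R,4aS,7R,8aS)-7-(4-allyl-2-chlorophenoxy)-4a,7-dimethyldecahydronaphthalen-2-yl]propan-2-ol; 21 2-allyl-4-(4,4,5,5-tetramethyl-1,3,2-dioxaborolan-2-yl)phenol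
Product: 22 target, 2-[(2R,4aS,7R,8aS)-7-{[3',5-diallyl-4'-hydroxy-(1,1'-biphenyl)-2-yl]oxy}-4a,7-dimethyldecahydronaphthalen-2-yl]propan-2-ol
Conditions: Pd(OAc)2 (5 mol %), SPhos (10 mol %), K3PO4, toluene/H2O, 90 °C
Reagents that add atoms: none
Why: Suzuki–Miyaura coupling with an electron-rich, bulky biarylphosphine allows oxidative addition into the hindered ortho-alkoxy aryl chloride, and the basic medium spares the acid-labile tertiary alkyl aryl ether, the free hydroxyl groups and both allyl groups.

Compound list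
1 | (+)-limonene oxide, (4R)-1-methyl-4-(prop-1-en-2-yl)-7-oxabicyclo[4.1.0]heptane, cis/trans mixture | CC(=C)[C@@H]1CCC2(C)OC2C1 | starting material
2 | (4R)-1-methyl-4-(prop-1-en-2-yl)cyclohexane-1,2-diol, diastereomer mixture | CC(=C)[C@@H]1CCC(C)(O)C(O)C1 | intermediate
3 | (3R)-6-oxo-3-(prop-1-en-2-yl)heptanal | CC(=O)CC[C@@H](C(C)=C)CC=O | intermediate
4 | (3E,6R)-6-(prop-1-en-2-yl)dec-3-ene-2,9-dione | CC(=O)CC[C@@H](C(C)=C)C/C=C/C(C)=O | intermediate
5 | (3E,6R)-10-methoxy-9-methyl-6-(prop-1-en-2-yl)deca-3,9-dien-2-one, E/Z mixture at C9 | COC=C(C)CC[C@@H](C(C)=C)C/C=C/C(C)=O | intermediate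
6 | (5R,7E)-2-methyl-9-oxo-5-(prop-1-en-2-yl)dec-7-enal, C2 epimers | O=CC(C)CC[C@@H](C(C)=C)C/C=C/C(C)=O | intermediate
7 | (3E,6R)-9-methyl-6-(prop-1-en-2-yl)-10-(pyrrolidin-1-yl)deca-3,9-dien-2-one | CC(=CN1CCCC1)CC[C@@H](C(C)=C)C/C=C/C(C)=O | intermediate
8 | (1R,2S,4R)-1-methyl-2-(2-oxopropyl)-4-(prop-1-en-2-yl)cyclohexane-1-carbaldehyde | O=C[C@]1(C)CC[C@@H](C(C)=C)C[C@H]1CC(C)=O | intermediate
9 | (4aR,7R,8aS)-4a-methyl-7-(prop-1-en-2-yl)-4a,5,6,7,8,8a-hexahydronaphthalen-2(1H)-one | O=C1C=C[C@]2(C)CC[C@@H](C(C)=C)C[C@H]2C1 | intermediate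
10 | lithium (4aS,7R,8aS)-4a-methyl-7-(prop-1-en-2-yl)-1,4,4a,5,6,7,8,8a-octahydronaphthalen-2-olate | [Li+].[O-]C1=CC[C@]2(C)CC[C@@H](C(C)=C)C[C@H]2C1 | intermediate
11 | (4aS,7R,8aS)-4a-methyl-7-(prop-1-en-2-yl)octahydronaphthalen-2(1H)-one | O=C1CC[C@]2(C)CC[C@@H](C(C)=C)C[C@H]2C1 | intermediate
12 | (2R,4aS,7R,8aS)-2,4a-dimethyl-7-(prop-1-en-2-yl)decahydronaphthalen-2-ol | O[C@]1(C)CC[C@]2(C)CC[C@@H](C(C)=C)C[C@H]2C1 | intermediate
13 | 4-bromo-2-chloro-1-iodobenzene | Clc1cc(Br)ccc1I | starting material
14 | 1,3,5-trimethoxybenzene | COc1cc(OC)cc(OC)c1 | starting material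
15 | (4-bromo-2-chlorophenyl)(hydroxy)(tosyloxy)-λ3-iodane | OI(OS(=O)(=O)c1ccc(C)cc1)c1ccc(Br)cc1Cl | intermediate
16 | (4-bromo-2-chlorophenyl)(2,4,6-trimethoxyphenyl)iodonium tosylate | COc1cc(OC)c([I+]c2ccc(Br)cc2Cl)c(OC)c1.Cc1ccc(cc1)S(=O)(=O)[O-] | intermediate
17 | 4-bromo-2-chloro-1-{[(2R,4aS,7R,8aS)-2,4a-dimethyl-7-(prop-1-en-2-yl)decahydronaphthalen-2-yl]oxy}benzene | Brc1ccc(O[C@]2(C)CC[C@]3(C)CC[C@@H](C(C)=C)C[C@H]3C2)c(Cl)c1 | intermediate
18 | 2-[(2R,4aS,7R,8aS)-7-(4-bromo-2-chlorophenoxy)-4a,7-dimethyldecahydronaphthalen-2-yl]propan-2-ol | Brc1ccc(O[C@]2(C)CC[C@]3(C)CC[C@@H](C(C)(C)O)C[C@H]3C2)c(Cl)c1 | intermediate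
19 | 2-[(2R,4aS,7R,8aS)-7-(4-allyl-2-chlorophenoxy)-4a,7-dimethyldecahydronaphthalen-2-yl]propan-2-ol | C=CCc1ccc(O[C@]2(C)CC[C@]3(C)CC[C@@H](C(C)(C)O)C[C@H]3C2)c(Cl)c1 | intermediate
20 | 2-allyl-4-bromophenol | C=CCc1cc(Br)ccc1O | starting material
21 | 2-allyl-4-(4,4,5,5-tetramethyl-1,3,2-dioxaborolan-2-yl)phenol | C=CCc1cc(B2OC(C)(C)C(C)(C)O2)ccc1O | intermediate
22 | 2-[(2R,4aS,7R,8aS)-7-{[3',5-diallyl-4'-hydroxy-(1,1'-biphenyl)-2-yl]oxy}-4a,7-dimethyldecahydronaphthalen-2-yl]propan-2-ol | C=CCc1ccc(O[C@]2(C)CC[C@]3(C)CC[C@@H](C(C)(C)O)C[C@H]3C2)c(-c2ccc(O)c(CC=C)c2)c1 | target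

Total step count: 12. Longest linear sequence: 10 (steps 1–6, 8–10 and 12).

Steps most likely to fail

Step 4. The preference for the chair transition state with axial methyl may be too small, so that cis ring fusion competes. Bond formation at the fully substituted enamine carbon may also be slow enough for intermolecular condensation to intervene. The fallback sets out from methyl enol ether 5, isolated by leaving out the acid stage of step 3, with its (E) isomer (methoxy cis to methyl) enriched by chromatography.
- Heating 5 with Yb(fod)3 in toluene should trigger an intramolecular inverse-electron-demand oxa-Diels–Alder reaction of the enone (as 1-oxadiene) with the enol ether. This forms the same C–C bond together with an O–C bond in one concerted event.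
- The product is (4aS,6R,8aR)-1-methoxy-3,8a-dimethyl-6-(prop-1-en-2-yl)-4a,5,6,7,8,8a-hexahydro-1H-isochromene F1. The usual endo orientation of the alkoxy group puts the methyl group endo and the tether exo, which corresponds to the trans fusion.
- Aqueous HCl in THF opens the temporary acetal ring to keto aldehyde 8, and KOH in MeOH closes ring A, so the route is rejoined at 9.

Step 8. Ligand coupling of the very hindered axial tertiary alkoxide may be slow, so that base-induced aryne formation from the iodonium salt or transfer of the wrong aryl group takes over. The fallback sets out from 12 and replaces the hypervalent iodine electrophile by nucleophilic aromatic substitution. The potassium alkoxide (KH, 18-crown-6, N,N-dimethylacetamide, 80–100 °C) displaces fluoride from commercial 4-bromo-2-chloro-1-fluorobenzene, activated by its two halogens. This comes back directly at 17 and makes no compound outside the list (entry F0).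

Step 3. The ylide may also olefinate the conjugated ketone, or may enolise and deconjugate the enone. The fallback sets out from 3 and masks the acceptor carbonyl at the amide level.
- Wittig reaction of 3 with Ph3P=CHC(O)N(OMe)Me gives (2E,5R)-N-methoxy-N-methyl-8-oxo-5-(prop-1-en-2-yl)non-2-enamide F2.
- Its only ketone is methoxymethylenated to (2E,5R)-N,9-dimethoxy-N,8-dimethyl-5-(prop-1-en-2-yl)nona-2,8-dienamide F3.
- MeMgBr (THF, 0 °C) converts the N-methoxy-N-methyl amide into the methyl ketone 5, and the aqueous HCl work-up hydrolyses the enol ether, so the route is rejoined at 6.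

Further compounds
F1 | step 4 | (4aS,6R,8aR)-1-methoxy-3,8a-dimethyl-6-(prop-1-en-2-yl)-4a,5,6,7,8,8a-hexahydro-1H-isochromene (C1 epimers) | COC1[C@]2(C)CC[C@@H](C(C)=C)C[C@H]2C=C(C)O1
F0 | step 8 | none | none
F2 | step 3 | (2E,5R)-N-methoxy-N-methyl-8-oxo-5-(prop-1-en-2-yl)non-2-enamide | CC(=O)CC[C@@H](C(C)=C)C/C=C/C(=O)N(C)OC
F3 | step 3 | (2E,5R)-N,9-dimethoxy-N,8-dimethyl-5-(prop-1-en-2-yl)nona-2,8-dienamide (E/Z mixture at C8) | COC=C(C)CC[C@@H](C(C)=C)C/C=C/C(=O)N(C)OC
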